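**Retrosynthetic overview**

- The target comes from double tigloylation of the anti-7,9-diol, which comes from catalyst-controlled hydrogenation of a cage β-diketone; the seven-membered ring is closed by a Claisen condensation (C8–C9) of a methyl ketone (Wacker oxidation of a vinyl group) onto the C9 ester.
- Key disconnection: the cyclobutane bond C10–C11, made by oxidative coupling of two enolate carbons (ester α-carbon C10 and enone α′-carbon C11) across a cis-4,5-disubstituted 3-methylcyclohexenone. This one step gives the bicyclo[3.1.1] core, the quaternary C10 and the C9/C1 1,4-dicarbonyl.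
- C4–C10 comes from a Johnson–Claisen rearrangement of a cis allylic alcohol (chirality transfer); the C1 ketone comes from allylic oxidation.
- The cyclohexenone comes from an organocatalytic Michael addition (sets C5) and aldol condensation of 3,3-dimethylpent-4-enal with ethyl vinyl ketone.
- Ring order: six-membered ring, then cyclobutane, then seven-membered ring.

Assumption: atom labels C1–C11 follow longipinane numbering of the target (C1 ketone; C2=C3 enone with methyl on C3; C4 and C11 cyclobutane CH; C5 cyclobutane CH bearing C6(CH3)2; C7 and C9 ester carbons; C8 CH2; C10 quaternary methyl carbon), the target being the (4R,5S,7R,9R,10R,11R) isomer; 3,3-dimethylpent-4-enal is taken as purchasable.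

**Route**

Step 1
Reactants: 1 3,3-dimethylpent-4-enal; 2 pent-1-en-3-one (ethyl vinyl ketone)
Product: 3 (2S)-2-(2-methylbut-3-en-2-yl)-5-oxoheptanal
Conditions: (S)-α,α-diphenylprolinol methyl ether (5 mol%), ethyl 3,4-dihydroxybenzoate (20 mol%), neat, 4 °C
Reagents that add atoms: none
Why: Enamine-catalysed asymmetric Michael addition of an aldehyde to a vinyl ketone, in which the (S)-catalyst shields one face of the E-enamine so that the new α-stereocentre (C5 of the target) is formed as S.

Step 2
Reactants: 3 (2S)-2-(2-methylbut-3-en-2-yl)-5-oxoheptanal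
Product: 5 (4R)-2-methyl-4-(2-methylbut-3-en-2-yl)cyclohex-2-en-1-one, via aldol adduct 4 (not isolated)
Conditions: KOH (0.2 equiv), n-Bu4NOH (cat.), Et2O/THF/H2O, reflux
Reagents that add atoms: none
Why: Intramolecular aldol condensation (Robinson-type closure) in which only the ethyl CH2 of the ketone can reach the aldehyde through a six-membered ring, placing the methyl on the enone α-carbon while the mild base leaves the C5 stereocentre untouched.

Step 3
Reactants: 5 (4R)-2-methyl-4-(2-methylbut-3-en-2-yl)cyclohex-2-en-1-one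
Product: 6 (1S,4R)-2-methyl-4-(2-methylbut-3-en-2-yl)cyclohex-2-en-1-ol
Conditions: (R)-2-methyl-CBS-oxazaborolidine (0.2 equiv), BH3·SMe2 (0.7 equiv), THF, −30 °C
Reagents that add atoms: none
Why: Corey–Bakshi–Shibata reduction, where the (R)-oxazaborolidine delivers hydride under catalyst control (alkenyl arm as the large group) to give the 1S carbinol that is cis to the C5 side chain.

Step 4
Reactants: 6 (1S,4R)-2-methyl-4-(2-methylbut-3-en-2-yl)cyclohex-2-en-1-ol; 7 triethyl orthopropionate
Product: 9 ethyl 2-[(1S,6R)-2-methyl-6-(2-methylbut-3-en-2-yl)cyclohex-2-en-1-yl]propanoate (both C10 epimers), via ketene acetal 8 (not isolated)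
Conditions: EtCO2H (0.1 equiv), xylenes, 140 °C, EtOH distilled off
Reagents that add atoms: none
Why: Johnson–Claisen rearrangement, in which the pseudoaxial C–O bond transfers its configuration suprafacially through the [3,3] shift so that C10 is attached at C4 cis to the C5 side chain and the ring alkene moves to C2=C3 (the propanoate stereocentre is erased later by enolisation).

Step 5
Reactants: 9 ethyl 2-[(1S,6R)-2-methyl-6-(2-methylbut-3-en-2-yl)cyclohex-2-en-1-yl]propanoate
Product: 10 ethyl 2-[(1S,6R)-2-methyl-6-(2-methylbut-3-en-2-yl)-4-oxocyclohex-2-en-1-yl]propanoate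
Conditions: dirhodium tetracaprolactamate Rh2(C6H10NO)4 (1 mol%), t-BuOOH (5 equiv), K2CO3 (0.5 equiv), CH2Cl2, rt
Reagents that add atoms: tert-butyl hydroperoxide, CC(C)(C)OO
Why: Allylic C–H oxidation by tert-butylperoxy radicals converts the only unhindered allylic CH2 (C1, next to the alkene CH) into the enone carbonyl, as in the pinene-to-verbenone oxidation, and the vinyl group has no allylic hydrogen.

Step 6
Reactants: 10 ethyl 2-[(1S,6R)-2-methyl-6-(2-methylbut-3-en-2-yl)-4-oxocyclohex-2-en-1-yl]propanoate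
Product: 12 ethyl (1R,5R,6R,7S)-2,6-dimethyl-7-(2-methylbut-3-en-2-yl)-4-oxobicyclo[3.1.1]hept-2-ene-6-carboxylate, via dilithium bis-enolate 11 (not isolated)
Conditions: LiN(iPr)2 (2.2 equiv), THF, −78 °C (inverse addition); then CuCl2 (2.3 equiv) in DMF, −78 → 0 °C, 0.01 M
Reagents that add atoms: none
Why: Proposed new method: intramolecular oxidative enolate heterocoupling in which the kinetic α′-dienolate carbon C11 and the ester enolate carbon C10 (both nucleophilic, held 1,3-diaxial on the cyclohexenone with the bulky C5 group equatorial) are joined by two one-electron oxidations with CuCl2, one enolate becoming a copper-bound α-carbonyl radical (enolonium equivalent) that is captured by the neighbouring enolate to close the cyclobutane; the closest known chemistry is the copper- or iron-mediated oxidative coupling of lithium enolates to 1,4-dicarbonyls, including intramolecular dianion couplings that give cyclobutane-1,2-diesters and bridged rings; C11 is fixed by the ring and at C10 the flat ester is expected to take the anti position beside the side chain, leaving methyl syn to the enone bridge.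

Step 7
Reactants: 12 ethyl (1R,5R,6R,7S)-2,6-dimethyl-7-(2-methylbut-3-en-2-yl)-4-oxobicyclo[3.1.1]hept-2-ene-6-carboxylate
Product: 13 ethyl (1R,5R,6R,7S)-2,6-dimethyl-7-(2-methyl-3-oxobutan-2-yl)-4-oxobicyclo[3.1.1]hept-2-ene-6-carboxylate
Conditions: PdCl2 (10 mol%), CuCl (1 equiv), O2 (1 atm), DMF/H2O 7:1, rt
Reagents that add atoms: water, O
Why: Tsuji–Wacker oxidation, in which Markovnikov hydroxypalladation of the terminal vinyl group gives the methyl ketone (C7, C8) while the trisubstituted enone and the ester are inert.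

Step 8
Reactants: 13 ethyl (1R,5R,6R,7S)-2,6-dimethyl-7-(2-methyl-3-oxobutan-2-yl)-4-oxobicyclo[3.1.1]hept-2-ene-6-carboxylate
Product: 14 (1R,2R,7S,8R)-2,6,6,9-tetramethyltricyclo[5.4.0.0^2,8]undec-9-ene-3,5,11-trione (longipin-2-ene-1,7,9-trione)
Conditions: KOC(CH3)3 (2.5 equiv), THF, 0 °C → rt; aq. HCl work-up
Reagents that add atoms: none
Why: Intramolecular Claisen (Dieckmann-type) condensation, in which the only enolisable carbon (the new methyl, C8) attacks the non-enolisable C9 ester held 1,3-diaxial to it on the cyclobutane, and deprotonation of the β-diketone drives closure of the seven-membered ring.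

Step 9
Reactants: 14 (1R,2R,7S,8R)-2,6,6,9-tetramethyltricyclo[5.4.0.0^2,8]undec-9-ene-3,5,11-trione
Product: 15 (1R,2R,3R,5R,7S,8R)-3,5-dihydroxy-2,6,6,9-tetramethyltricyclo[5.4.0.0^2,8]undec-9-en-11-one ((7R,9R)-7,9-dihydroxylongipin-2-en-1-one)
Conditions: RuCl2[(S)-BINAP] (2 mol%), H2 (80 atm), MeOH, 50 °C
Reagents that add atoms: none
Why: Noyori asymmetric hydrogenation of a β-diketone, in which the chelated ruthenium–(S)-BINAP hydride reduces both ring carbonyls under catalyst control to the anti (7R,9R) diol because the cage gives almost no facial bias of its own and the hindered enone is not reduced.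

Step 10
Reactants: 15 (7R,9R)-7,9-dihydroxylongipin-2-en-1-one; 16 (E)-2-methylbut-2-enoyl chloride (tigloyl chloride)
Product: 17 (4R,5S,7R,9R,10R,11R)-7,9-bis[(E)-2-methylbut-2-enoyloxy]longipin-2-en-1-one (CNP0236543.5)
Conditions: 16 (4 equiv), Et3N (6 equiv), DMAP (0.5 equiv), CH2Cl2, 40 °C
Reagents that add atoms: none
Why: DMAP-catalysed acylation (nucleophilic catalysis) esterifies both secondary alcohols without touching the stereocentres, and the E-configured tigloyl group is the thermodynamic isomer and is retained.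

**Compound list**

1 | 3,3-dimethylpent-4-enal | O=CCC(C)(C)C=C | starting material
2 | pent-1-en-3-one (ethyl vinyl ketone) | CCC(=O)C=C | starting material
3 | (2S)-2-(2-methylbut-3-en-2-yl)-5-oxoheptanal | O=C[C@@H](CCC(=O)CC)C(C)(C)C=C | intermediate
4 | (4S)-3-hydroxy-2-methyl-4-(2-methylbut-3-en-2-yl)cyclohexan-1-one (aldol adduct) | O=C1C(C)C(O)[C@H](C(C)(C)C=C)CC1 | intermediate (not isolated)
5 | (4R)-2-methyl-4-(2-methylbut-3-en-2-yl)cyclohex-2-en-1-one | O=C1C(C)=C[C@H](C(C)(C)C=C)CC1 | intermediate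
6 | (1S,4R)-2-methyl-4-(2-methylbut-3-en-2-yl)cyclohex-2-en-1-ol | O[C@@H]1C(C)=C[C@H](C(C)(C)C=C)CC1 | intermediate
7 | triethyl orthopropionate (1,1,1-triethoxypropane) | CCC(OCC)(OCC)OCC | starting material
8 | (3R,6S)-6-[(1-ethoxyprop-1-en-1-yl)oxy]-1-methyl-3-(2-methylbut-3-en-2-yl)cyclohex-1-ene (ketene acetal) | CCOC(=CC)O[C@@H]1C(C)=C[C@H](C(C)(C)C=C)CC1 | intermediate (not isolated)
9 | ethyl 2-[(1S,6R)-2-methyl-6-(2-methylbut-3-en-2-yl)cyclohex-2-en-1-yl]propanoate | CCOC(=O)C(C)[C@@H]1[C@H](C(C)(C)C=C)CCC=C1C | intermediate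
10 | ethyl 2-[(1S,6R)-2-methyl-6-(2-methylbut-3-en-2-yl)-4-oxocyclohex-2-en-1-yl]propanoate | CCOC(=O)C(C)[C@@H]1[C@H](C(C)(C)C=C)CC(=O)C=C1C | intermediate
11 | dilithium bis-enolate of 10 (ester enolate at C10, cross-conjugated dienolate at C11=C1) | [Li]OC(OCC)=C(C)[C@@H]1[C@H](C(C)(C)C=C)C=C(O[Li])C=C1C | intermediate (not isolated)
12 | ethyl (1R,5R,6R,7S)-2,6-dimethyl-7-(2-methylbut-3-en-2-yl)-4-oxobicyclo[3.1.1]hept-2-ene-6-carboxylate | CCOC(=O)[C@@]1(C)[C@@H]2C(=O)C=C(C)[C@H]1[C@@H]2C(C)(C)C=C | intermediate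
13 | ethyl (1R,5R,6R,7S)-2,6-dimethyl-7-(2-methyl-3-oxobutan-2-yl)-4-oxobicyclo[3.1.1]hept-2-ene-6-carboxylate | CCOC(=O)[C@@]1(C)[C@@H]2C(=O)C=C(C)[C@H]1[C@@H]2C(C)(C)C(C)=O | intermediate
14 | (1R,2R,7S,8R)-2,6,6,9-tetramethyltricyclo[5.4.0.0^2,8]undec-9-ene-3,5,11-trione | O=C1CC(=O)[C@@]2(C)[C@@H]3C(=O)C=C(C)[C@H]2[C@@H]3C1(C)C | intermediate
15 | (1R,2R,3R,5R,7S,8R)-3,5-dihydroxy-2,6,6,9-tetramethyltricyclo[5.4.0.0^2,8]undec-9-en-11-one | O[C@@H]1C[C@@H](O)[C@@]2(C)[C@@H]3C(=O)C=C(C)[C@H]2[C@@H]3C1(C)C | intermediate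
16 | (E)-2-methylbut-2-enoyl chloride (tigloyl chloride) | C/C=C(\C)C(Cl)=O | starting material
17 | (4R,5S,7R,9R,10R,11R)-7,9-bis[(E)-2-methylbut-2-enoyloxy]longipin-2-en-1-one | C/C=C(\C)C(=O)O[C@@H]1C[C@@H](OC(=O)/C(C)=C/C)[C@@]2(C)[C@@H]3C(=O)C=C(C)[C@H]2[C@@H]3C1(C)C | target

**Step count and risks**

Total step count: 10. Longest linear sequence: 10 (fully linear from 1).

Three steps most likely to fail:

Step 6, the oxidative cyclobutane closure. It may lose to intermolecular coupling, to Dieckmann-type attack of the C11 enolate on the ester, to radical 5-exo addition onto the vinyl group, to oxidation of the dienolate to a phenol, or to the wrong C10 epimer. The fallback sets out from 10 and replaces the oxidative coupling by a two-electron alkylation of the ester enolate on an oxidised α′-carbon. TBSOTf/Et3N gives ethyl 2-[(1S,6S)-4-{[tert-butyl(dimethyl)silyl]oxy}-2-methyl-6-(2-methylbut-3-en-2-yl)cyclohexa-2,4-dien-1-yl]propanoate F1. Rubottom oxidation (dimethyldioxirane, then acid) anti to the C5 side chain gives ethyl 2-[(1S,5R,6R)-5-hydroxy-2-methyl-6-(2-methylbut-3-en-2-yl)-4-oxocyclohex-2-en-1-yl]propanoate F2. MsCl/Et3N gives ethyl 2-[(1S,5R,6R)-5-(methanesulfonyloxy)-2-methyl-6-(2-methylbut-3-en-2-yl)-4-oxocyclohex-2-en-1-yl]propanoate F3. KN(SiMe3)2 at −78 °C then lets the ester enolate displace the mesylate from the opposite face with inversion, and the route comes back at 12.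

Step 9, the double hydrogenation. Both carbonyls of the cyclic β-diketone are flanked by quaternary carbons, so the ruthenium catalyst may be slow or give the wrong sense. The fallback sets out from 14 and is stepwise. A ketoreductase (NADPH recycled with glucose and glucose dehydrogenase) chosen for R selectivity reduces one carbonyl to (4R,5S,9R,10R,11R)-9-hydroxylongipin-2-ene-1,7-dione F4. Hydroxyl-directed anti reduction with Me4NBH(OAc)3 in MeCN/AcOH at −30 °C then sets C7, and the route comes back at 15.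

Step 3, the catalyst-controlled 1,2-reduction. It must override the substrate preference for the trans alcohol, and the cis alcohol is what the Claisen step needs. The fallback sets out from 5 and accepts the substrate-controlled product. NaBH4/CeCl3 in MeOH at −78 °C gives (1R,4R)-2-methyl-4-(2-methylbut-3-en-2-yl)cyclohex-2-en-1-ol F5. Mitsunobu esterification with propanoic acid (PPh3, diisopropyl azodicarboxylate) inverts the carbinol to (1S,4R)-2-methyl-4-(2-methylbut-3-en-2-yl)cyclohex-2-en-1-yl propanoate F6. Ireland–Claisen rearrangement (LiN(iPr)2, Me3SiCl, THF, −78 → 60 °C, acidic work-up) gives 2-[(1S,6R)-2-methyl-6-(2-methylbut-3-en-2-yl)cyclohex-2-en-1-yl]propanoic acid F7. EtI/K2CO3 in DMF then gives the ethyl ester, and the route comes back at 9.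

**Further compounds**

F1 | step 6 | ethyl 2-[(1S,6S)-4-{[tert-butyl(dimethyl)silyl]oxy}-2-methyl-6-(2-methylbut-3-en-2-yl)cyclohexa-2,4-dien-1-yl]propanoate | CCOC(=O)C(C)[C@@H]1[C@H](C(C)(C)C=C)C=C(O[Si](C)(C)C(C)(C)C)C=C1C
F2 | step 6 | ethyl 2-[(1S,5R,6R)-5-hydroxy-2-methyl-6-(2-methylbut-3-en-2-yl)-4-oxocyclohex-2-en-1-yl]propanoate | CCOC(=O)C(C)[C@@H]1[C@H](C(C)(C)C=C)[C@@H](O)C(=O)C=C1C
F3 | step 6 | ethyl 2-[(1S,5R,6R)-5-(methanesulfonyloxy)-2-methyl-6-(2-methylbut-3-en-2-yl)-4-oxocyclohex-2-en-1-yl]propanoate | CCOC(=O)C(C)[C@@H]1[C@H](C(C)(C)C=C)[C@@H](OS(C)(=O)=O)C(=O)C=C1C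
F4 | step 9 | (4R,5S,9R,10R,11R)-9-hydroxylongipin-2-ene-1,7-dione | O=C1C[C@@H](O)[C@@]2(C)[C@@H]3C(=O)C=C(C)[C@H]2[C@@H]3C1(C)C
F5 | step 3 | (1R,4R)-2-methyl-4-(2-methylbut-3-en-2-yl)cyclohex-2-en-1-ol | O[C@H]1C(C)=C[C@H](C(C)(C)C=C)CC1
F6 | step 3 | (1S,4R)-2-methyl-4-(2-methylbut-3-en-2-yl)cyclohex-2-en-1-yl propanoate | CCC(=O)O[C@@H]1C(C)=C[C@H](C(C)(C)C=C)CC1
F7 | step 3 | 2-[(1S,6R)-2-methyl-6-(2-methylbut-3-en-2-yl)cyclohex-2-en-1-yl]propanoic acid | OC(=O)C(C)[C@@H]1[C@H](C(C)(C)C=C)CCC=C1C
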